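The route rests on the O1–C2 bond of the pyran ring. C2 is a tertiary carbon bound to O1 and sits beside the C3=C4 alkene, so it can be traced back to the tertiary carbon of a 2,3-epoxide whose other carbon carries an aryl ketone (future C4). In one operation acid strips two methoxymethyl ethers and a freed resorcinol oxygen attacks C2 in a 6-endo sense with inversion, closing the pyranone ring and transferring the Sharpless-derived epoxide configuration to C2; C3 and C4 stay oxygenated for later conversion into the alkene. The precursor is a 2,6-bis(methoxymethoxy)-3,4,5-trimethoxyphenyl epoxy ketone already carrying the (1S,2S)-trimethylcyclohexenylethyl side chain.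

Key step: step 17

Assumption: in step 2 the (R,R)-diazaborolidine controller is taken to deliver the (2S,3S) acid; if the sense of induction is the reverse, the (S,S)-antipode is used and nothing else changes.

Step 1
Reactants: 1 geraniol; 2 propionyl chloride
Product: 3 geranyl propionate
Conditions: pyridine, DMAP (cat.), CH2Cl2, 0 °C to rt
Reagents that add atoms: none
Why: Acylation of the primary allylic alcohol by the acid chloride (nucleophilic acyl substitution, pyridine as acid scavenger) should be clean, creates no stereocentre and leaves the E-alkene untouched.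

Step 2
Reactants: 3 geranyl propionate
Product: 5 (2S,3S)-3-ethenyl-2,3,7-trimethyloct-6-enoic acid, via boron ketene acetal 4 (not isolated)
Conditions: (R,R)-bromodiazaborolidine controller (made in the flask from the (R,R)-bis-sulfonamide and BBr3 in CH2Cl2, volatiles removed), Et3N, toluene/hexane, −78 °C, then −20 °C; aq. work-up
Reagents that add atoms: none
Why: Enantioselective Ireland–Claisen rearrangement, in which Et3N in toluene/hexane should give the boron ketene acetal with the methyl cis to the allylic oxygen, the chair [3,3]-shift places that methyl axial and the homoprenyl arm of the E-alkene equatorial to give the like relationship between the new centres C2 and C3, and the C2-symmetric diazaborolidine on boron shields one enolate face so that both are fixed as 2S,3S.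

Step 3
Reactants: 5 (2S,3S)-3-ethenyl-2,3,7-trimethyloct-6-enoic acid
Product: 7 (2S,3S)-3-ethenyl-N-methoxy-N,2,3,7-tetramethyloct-6-enamide, via acyl imidazole 6 (not isolated)
Conditions: 1,1'-carbonyldiimidazole, CH2Cl2, rt; then MeNHOMe·HCl, rt
Reagents that add atoms: N,O-dimethylhydroxylamine hydrochloride, CNOC.Cl
Why: Amide formation through the acyl imidazole works for hindered acids under neutral conditions, so the α-stereocentre C2 should not epimerise and no new stereocentre is formed.

Step 4
Reactants: 8 methyl acetoacetate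
Product: 9 methyl (2E)-3-{[(trifluoromethyl)sulfonyl]oxy}but-2-enoate
Conditions: Tf2O, aq. Me4NOH, hexanes, 5 °C
Reagents that add atoms: trifluoromethanesulfonic anhydride, O=S(=O)(OS(=O)(=O)C(F)(F)F)C(F)(F)F
Why: O-Sulfonylation of the non-chelated tetramethylammonium enolate of the β-keto ester should place the triflate trans to the ester (stereoselective enol triflate formation), giving the E-isomer needed for the later coupling.

Step 5
Reactants: 9 methyl (2E)-3-{[(trifluoromethyl)sulfonyl]oxy}but-2-enoate
Product: 10 (2E)-4-hydroxybut-2-en-2-yl trifluoromethanesulfonate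
Conditions: i-Bu2AlH, CH2Cl2, −78 °C; then aq. KNaC4H4O6 (potassium sodium tartrate)
Reagents that add atoms: none
Why: Aluminium hydride 1,2-reduction of the conjugated ester to the allylic alcohol at low temperature should leave the vinyl triflate and its E geometry intact.

Step 6
Reactants: 7 (2S,3S)-3-ethenyl-N-methoxy-N,2,3,7-tetramethyloct-6-enamide; 10 (2E)-4-hydroxybut-2-en-2-yl trifluoromethanesulfonate
Product: 12 (2S,3S)-3-[(3E)-5-hydroxy-3-methylpent-3-en-1-yl]-N-methoxy-N,2,3,7-tetramethyloct-6-enamide, via B-alkyl-9-BBN adduct 11 (not isolated)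
Conditions: 9-BBN, THF, rt; then aq. K3PO4, 10, PdCl2(dppf) (cat.), AsPh3 (cat.), DMF, rt
Reagents that add atoms: none
Why: 9-BBN hydroborates only the monosubstituted vinyl group in the anti-Markovnikov sense (the trisubstituted alkene and the Weinreb amide do not react) and the primary alkylborane then undergoes B-alkyl Suzuki–Miyaura coupling with the vinyl triflate with retention of the E geometry, no stereocentre being formed.

Step 7
Reactants: 12 (2S,3S)-3-[(3E)-5-hydroxy-3-methylpent-3-en-1-yl]-N-methoxy-N,2,3,7-tetramethyloct-6-enamide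
Product: 13 (3S,4S)-4-[(3E)-5-hydroxy-3-methylpent-3-en-1-yl]-3,4,8-trimethylnon-7-en-2-one
Conditions: MeMgBr (excess), THF, 0 °C to rt; aq. NH4Cl
Reagents that add atoms: methylmagnesium bromide, C[Mg]Br
Why: Grignard addition to the Weinreb amide stops at the chelated tetrahedral intermediate and releases the methyl ketone only on work-up (Weinreb ketone synthesis), the free hydroxyl merely consuming one equivalent of reagent and the α-stereocentre staying untouched.

Step 8
Reactants: 13 (3S,4S)-4-[(3E)-5-hydroxy-3-methylpent-3-en-1-yl]-3,4,8-trimethylnon-7-en-2-one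
Product: 14 (2E,6S,7R)-3,6,7,8-tetramethyl-6-(4-methylpent-3-en-1-yl)nona-2,8-dien-1-ol
Conditions: Ph3PCH3Br, KOt-Bu (excess of both), THF, 0 °C to rt
Reagents that add atoms: methyltriphenylphosphonium bromide, C[P+](c1ccccc1)(c1ccccc1)c1ccccc1.[Br-]
Why: Wittig methylenation converts the ketone into the 1,1-disubstituted alkene, and because the only stereogenic α-carbon is tertiary and flanked by the quaternary centre its deprotonation by the ylide should be too slow to erode the configuration.

Step 9
Reactants: 14 (2E,6S,7R)-3,6,7,8-tetramethyl-6-(4-methylpent-3-en-1-yl)nona-2,8-dien-1-ol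
Product: 15 [(2S,3S)-3-methyl-3-[(3S,4R)-3,4,5-trimethyl-3-(4-methylpent-3-en-1-yl)hex-5-en-1-yl]oxiran-2-yl]methanol
Conditions: Ti(Oi-Pr)4 (cat.), (2R,3R)-(+)-diethyl tartrate (cat.), t-BuOOH, 4 Å molecular sieves, CH2Cl2, −20 °C
Reagents that add atoms: tert-butyl hydroperoxide, CC(C)(C)OO
Why: Sharpless asymmetric epoxidation, in which the titanium tartrate complex binds the allylic hydroxyl and the (2R,3R)-tartrate delivers oxygen to the alkene face that gives the (2S,3S)-epoxide, as for geraniol, under reagent control, while the two alkenes lacking a directing hydroxyl are left alone.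

Step 10
Reactants: 15 [(2S,3S)-3-methyl-3-[(3S,4R)-3,4,5-trimethyl-3-(4-methylpent-3-en-1-yl)hex-5-en-1-yl]oxiran-2-yl]methanol
Product: 16 [(2S,3S)-3-methyl-3-{2-[(1S,2S)-1,2,3-trimethylcyclohex-3-en-1-yl]ethyl}oxiran-2-yl]methanol
Conditions: second-generation Grubbs catalyst (H2IMes)(PCy3)Cl2Ru=CHPh (cat.), CH2Cl2, high dilution, 40 °C
Reagents that add atoms: none
Why: Ring-closing metathesis between the 1,1-disubstituted alkene and the prenyl-type alkene, the only two metathesis-active alkenes now that the chain alkene is an epoxide, should close the six-membered ring with loss of 2-methylpropene, helped by the Thorpe–Ingold effect of the quaternary carbon, without touching any stereocentre.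

Step 11
Reactants: 16 [(2S,3S)-3-methyl-3-{2-[(1S,2S)-1,2,3-trimethylcyclohex-3-en-1-yl]ethyl}oxiran-2-yl]methanol
Product: 17 (2R,3S)-3-methyl-3-{2-[(1S,2S)-1,2,3-trimethylcyclohex-3-en-1-yl]ethyl}oxirane-2-carbaldehyde
Conditions: TEMPO (cat.), PhI(OAc)2, CH2Cl2, rt
Reagents that add atoms: none
Why: Nitroxyl-catalysed oxidation of the primary alcohol stops at the aldehyde under near-neutral conditions, so the epoxide, the ring alkene and the α-stereocentre should survive.

Step 12
Reactants: 18 1,2,3-trimethoxybenzene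
Product: 19 1,5-dibromo-2,3,4-trimethoxybenzene
Conditions: NBS (2 equiv), MeCN, 0 °C to rt
Reagents that add atoms: N-bromosuccinimide, O=C1CCC(=O)N1Br
Why: Electrophilic aromatic bromination should go twice to the two equivalent positions that are ortho to one outer methoxy group and para to the other, giving the symmetrical dibromide.

Step 13
Reactants: 19 1,5-dibromo-2,3,4-trimethoxybenzene
Product: 21 4,5,6-trimethoxybenzene-1,3-diol, via bis(pinacol boronate) 20 (not isolated)
Conditions: B2pin2, KOAc, PdCl2(dppf) (cat.), 1,4-dioxane, 90 °C; then aq. H2O2, THF, 0 °C to rt, under argon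
Reagents that add atoms: hydrogen peroxide, OO
Why: Miyaura borylation of both C–Br bonds followed by peroxide oxidation of the aryl boronates (1,2-aryl shift from boron to oxygen) converts each bromide into a phenol at the same carbon.

Step 14
Reactants: 21 4,5,6-trimethoxybenzene-1,3-diol
Product: 22 1,2,3-trimethoxy-4,6-bis(methoxymethoxy)benzene
Conditions: NaH, MOMCl, DMF, 0 °C to rt
Reagents that add atoms: chloromethyl methyl ether, COCCl
Why: Double O-alkylation of the bis-phenoxide with chloromethyl methyl ether (Williamson ether synthesis) installs two acetal groups that both direct the later lithiation and come off under mild acid.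

Step 15
Reactants: 17 (2R,3S)-3-methyl-3-{2-[(1S,2S)-1,2,3-trimethylcyclohex-3-en-1-yl]ethyl}oxirane-2-carbaldehyde; 22 1,2,3-trimethoxy-4,6-bis(methoxymethoxy)benzene
Product: 24 [2,6-bis(methoxymethoxy)-3,4,5-trimethoxyphenyl][(2S,3S)-3-methyl-3-{2-[(1S,2S)-1,2,3-trimethylcyclohex-3-en-1-yl]ethyl}oxiran-2-yl]methanol (both carbinol epimers), via aryllithium 23 (not isolated)
Conditions: 22, n-BuLi, THF, 0 °C; then 17, −78 °C; aq. NH4Cl
Reagents that add atoms: none
Why: Directed ortho-metalation removes the only ring hydrogen, flanked by both methoxymethoxy groups, and the aryllithium adds to the aldehyde carbonyl faster than it opens the epoxide at −78 °C, the new carbinol centre being formed as a mixture that is irrelevant because it is oxidised in the next step.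

Step 16
Reactants: 24 [2,6-bis(methoxymethoxy)-3,4,5-trimethoxyphenyl][(2S,3S)-3-methyl-3-{2-[(1S,2S)-1,2,3-trimethylcyclohex-3-en-1-yl]ethyl}oxiran-2-yl]methanol
Product: 25 [2,6-bis(methoxymethoxy)-3,4,5-trimethoxyphenyl][(2R,3S)-3-methyl-3-{2-[(1S,2S)-1,2,3-trimethylcyclohex-3-en-1-yl]ethyl}oxiran-2-yl]methanone
Conditions: (n-Pr4N)[RuO4] (cat.), N-methylmorpholine N-oxide, 4 Å molecular sieves, CH2Cl2, rt
Reagents that add atoms: none
Why: Perruthenate-catalysed oxidation (Ley–Griffith) of the secondary benzylic alcohol under neutral conditions should give the aryl ketone without disturbing the epoxide, the acetals or the alkene, and it removes the stereo-random carbinol centre.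

Step 17
Reactants: 25 [2,6-bis(methoxymethoxy)-3,4,5-trimethoxyphenyl][(2R,3S)-3-methyl-3-{2-[(1S,2S)-1,2,3-trimethylcyclohex-3-en-1-yl]ethyl}oxiran-2-yl]methanone
Product: 27 (2R,3R)-3,5-dihydroxy-6,7,8-trimethoxy-2-methyl-2-{2-[(1S,2S)-1,2,3-trimethylcyclohex-3-en-1-yl]ethyl}-2,3-dihydro-4H-chromen-4-one, via diphenol epoxy ketone 26 (not isolated)
Conditions: NaHSO4·SiO2, CH2Cl2, rt
Reagents that add atoms: none
Why: The solid acid hydrolyses both aryl methoxymethyl acetals, which are activated by the ortho carbonyl, and one of the two equivalent phenol oxygens then attacks the protonated epoxide at C2, the tertiary carbon remote from the carbonyl, from the side opposite the epoxide oxygen, forming O1–C2 and leaving the epoxide oxygen as the C3 hydroxyl. The closest known reaction type is the acid-promoted cyclisation of 2'-hydroxychalcone epoxides to 3-hydroxychroman-4-ones, together with the endo opening of trisubstituted epoxides by phenols at the tertiary carbon. The pyranone ring is closed in the 6-endo-tet mode. The new stereocentre C2 is controlled by the epoxide configuration installed in step 9, which is inverted in the SN2-like opening, and C3 keeps its configuration because its C–O bond is not broken. The step needs 6-endo over 5-exo closure and clean inversion: the tertiary character of C2 and the deactivation of C3 by the adjacent carbonyl secure the first, and the non-nucleophilic hydrogen sulfate in CH2Cl2, with no competing nucleophile, secures the second. Should a methoxymethyl ether oxygen attack before it is hydrolysed, loss of the methoxymethyl cation leads to the same product.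

Step 18
Reactants: 27 (2R,3R)-3,5-dihydroxy-6,7,8-trimethoxy-2-methyl-2-{2-[(1S,2S)-1,2,3-trimethylcyclohex-3-en-1-yl]ethyl}-2,3-dihydro-4H-chromen-4-one
Product: 28 (2R)-5-hydroxy-6,7,8-trimethoxy-2-methyl-2-{2-[(1S,2S)-1,2,3-trimethylcyclohex-3-en-1-yl]ethyl}-2,3-dihydro-4H-chromen-4-one
Conditions: SmI2, THF/MeOH, −78 °C
Reagents that add atoms: none
Why: Samarium diiodide reduction of an α-hydroxy ketone, in which electron transfer to the aryl ketone gives a ketyl that expels the C3 hydroxyl and the resulting samarium enolate is protonated by methanol at −78 °C before it can open the pyranone ring by a retro-oxa-Michael reaction, so the C2 configuration is kept and no new stereocentre arises.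

Step 19
Reactants: 28 (2R)-5-hydroxy-6,7,8-trimethoxy-2-methyl-2-{2-[(1S,2S)-1,2,3-trimethylcyclohex-3-en-1-yl]ethyl}-2,3-dihydro-4H-chromen-4-one
Product: 29 (2R)-6,7,8-trimethoxy-2-methyl-2-{2-[(1S,2S)-1,2,3-trimethylcyclohex-3-en-1-yl]ethyl}-3,4-dihydro-2H-chromene-4,5-diol (both C4 epimers)
Conditions: LiAlH4, THF, 0 °C; then aq. KNaC4H4O6
Reagents that add atoms: none
Why: Hydride reduction of the hydrogen-bonded aryl ketone gives the benzylic alcohol, the C4 centre being formed as a mixture that is of no consequence because C4 becomes sp2 in the next step.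

Step 20
Reactants: 29 (2R)-6,7,8-trimethoxy-2-methyl-2-{2-[(1S,2S)-1,2,3-trimethylcyclohex-3-en-1-yl]ethyl}-3,4-dihydro-2H-chromene-4,5-diol
Product: 30 (2R)-6,7,8-trimethoxy-2-methyl-2-{2-[(1S,2S)-1,2,3-trimethylcyclohex-3-en-1-yl]ethyl}-2H-chromen-5-ol (target)
Conditions: PPTS (cat.), toluene, 4 Å molecular sieves, 50 °C, dark
Reagents that add atoms: none
Why: Acid-catalysed dehydration (E1), in which the C4 hydroxyl ionises easily because the cation is stabilised by the ortho and para oxygens of ring A (ortho-quinone methide character) and loss of a C3 proton, the only one available since C2 is quaternary, gives the conjugated C3=C4 alkene without touching C2 or the side-chain alkene.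

Compound list
1 | geraniol, (2E)-3,7-dimethylocta-2,6-dien-1-ol | CC(C)=CCC/C(C)=C/CO | starting material
2 | propionyl chloride | CCC(=O)Cl | starting material
3 | geranyl propionate, (2E)-3,7-dimethylocta-2,6-dien-1-yl propanoate | CCC(=O)OC/C=C(\C)CCC=C(C)C | intermediate
4 | O-boryl ketene acetal of 3 (methyl cis to the geranyloxy oxygen; boron carries the (4R,5R)-1,3-bis{[3,5-bis(trifluoromethyl)phenyl]sulfonyl}-4,5-diphenyl-1,3,2-diazaborolidine ring) | C/C=C(\OC/C=C(\C)CCC=C(C)C)OB1N(S(=O)(=O)c2cc(C(F)(F)F)cc(C(F)(F)F)c2)[C@H](c2ccccc2)[C@@H](c2ccccc2)N1S(=O)(=O)c1cc(C(F)(F)F)cc(C(F)(F)F)c1 | intermediate (not isolated)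
5 | (2S,3S)-3-ethenyl-2,3,7-trimethyloct-6-enoic acid | C=C[C@](C)(CCC=C(C)C)[C@H](C)C(=O)O | intermediate
6 | (2S,3S)-3-ethenyl-1-(1H-imidazol-1-yl)-2,3,7-trimethyloct-6-en-1-one (acyl imidazole) | C=C[C@](C)(CCC=C(C)C)[C@H](C)C(=O)n1ccnc1 | intermediate (not isolated)
7 | (2S,3S)-3-ethenyl-N-methoxy-N,2,3,7-tetramethyloct-6-enamide | C=C[C@](C)(CCC=C(C)C)[C@H](C)C(=O)N(C)OC | intermediate
8 | methyl acetoacetate | COC(=O)CC(C)=O | starting material
9 | methyl (2E)-3-{[(trifluoromethyl)sulfonyl]oxy}but-2-enoate (triflate trans to ester) | COC(=O)/C=C(\C)OS(=O)(=O)C(F)(F)F | intermediate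
10 | (2E)-4-hydroxybut-2-en-2-yl trifluoromethanesulfonate | OC/C=C(\C)OS(=O)(=O)C(F)(F)F | intermediate
11 | B-alkyl-9-BBN adduct of 7 (boron on the terminal carbon of the former vinyl group) | B1(C2CCCC1CCC2)CC[C@](C)(CCC=C(C)C)[C@H](C)C(=O)N(C)OC | intermediate (not isolated)
12 | (2S,3S)-3-[(3E)-5-hydroxy-3-methylpent-3-en-1-yl]-N-methoxy-N,2,3,7-tetramethyloct-6-enamide | OC/C=C(\C)CC[C@](C)(CCC=C(C)C)[C@H](C)C(=O)N(C)OC | intermediate
13 | (3S,4S)-4-[(3E)-5-hydroxy-3-methylpent-3-en-1-yl]-3,4,8-trimethylnon-7-en-2-one | OC/C=C(\C)CC[C@](C)(CCC=C(C)C)[C@H](C)C(C)=O | intermediate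
14 | (2E,6S,7R)-3,6,7,8-tetramethyl-6-(4-methylpent-3-en-1-yl)nona-2,8-dien-1-ol | OC/C=C(\C)CC[C@](C)(CCC=C(C)C)[C@H](C)C(C)=C | intermediate
15 | [(2S,3S)-3-methyl-3-[(3S,4R)-3,4,5-trimethyl-3-(4-methylpent-3-en-1-yl)hex-5-en-1-yl]oxiran-2-yl]methanol | OC[C@@H]1O[C@@]1(C)CC[C@](C)(CCC=C(C)C)[C@H](C)C(C)=C | intermediate
16 | [(2S,3S)-3-methyl-3-{2-[(1S,2S)-1,2,3-trimethylcyclohex-3-en-1-yl]ethyl}oxiran-2-yl]methanol (ring methyls at C1 and C2 cis) | OC[C@@H]1O[C@@]1(C)CC[C@]1(C)CCC=C(C)[C@H]1C | intermediate
17 | (2R,3S)-3-methyl-3-{2-[(1S,2S)-1,2,3-trimethylcyclohex-3-en-1-yl]ethyl}oxirane-2-carbaldehyde | O=C[C@@H]1O[C@@]1(C)CC[C@]1(C)CCC=C(C)[C@H]1C | intermediate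
18 | 1,2,3-trimethoxybenzene | COc1cccc(OC)c1OC | starting material
19 | 1,5-dibromo-2,3,4-trimethoxybenzene | COc1c(Br)cc(Br)c(OC)c1OC | intermediate
20 | 2,2'-(4,5,6-trimethoxy-1,3-phenylene)bis(4,4,5,5-tetramethyl-1,3,2-dioxaborolane) | COc1c(B2OC(C)(C)C(C)(C)O2)cc(B2OC(C)(C)C(C)(C)O2)c(OC)c1OC | intermediate (not isolated)
21 | 4,5,6-trimethoxybenzene-1,3-diol | COc1c(O)cc(O)c(OC)c1OC | intermediate
22 | 1,2,3-trimethoxy-4,6-bis(methoxymethoxy)benzene | COCOc1cc(OCOC)c(OC)c(OC)c1OC | intermediate
23 | [2,6-bis(methoxymethoxy)-3,4,5-trimethoxyphenyl]lithium | [Li]c1c(OCOC)c(OC)c(OC)c(OC)c1OCOC | intermediate (not isolated)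
24 | [2,6-bis(methoxymethoxy)-3,4,5-trimethoxyphenyl][(2S,3S)-3-methyl-3-{2-[(1S,2S)-1,2,3-trimethylcyclohex-3-en-1-yl]ethyl}oxiran-2-yl]methanol, both carbinol epimers | COCOc1c(OC)c(OC)c(OC)c(OCOC)c1C(O)[C@@H]1O[C@@]1(C)CC[C@]1(C)CCC=C(C)[C@H]1C | intermediate
25 | [2,6-bis(methoxymethoxy)-3,4,5-trimethoxyphenyl][(2R,3S)-3-methyl-3-{2-[(1S,2S)-1,2,3-trimethylcyclohex-3-en-1-yl]ethyl}oxiran-2-yl]methanone (key-step precursor) | COCOc1c(OC)c(OC)c(OC)c(OCOC)c1C(=O)[C@@H]1O[C@@]1(C)CC[C@]1(C)CCC=C(C)[C@H]1C | intermediate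
26 | (2,6-dihydroxy-3,4,5-trimethoxyphenyl)[(2R,3S)-3-methyl-3-{2-[(1S,2S)-1,2,3-trimethylcyclohex-3-en-1-yl]ethyl}oxiran-2-yl]methanone | Oc1c(OC)c(OC)c(OC)c(O)c1C(=O)[C@@H]1O[C@@]1(C)CC[C@]1(C)CCC=C(C)[C@H]1C | intermediate (not isolated)
27 | (2R,3R)-3,5-dihydroxy-6,7,8-trimethoxy-2-methyl-2-{2-[(1S,2S)-1,2,3-trimethylcyclohex-3-en-1-yl]ethyl}-2,3-dihydro-4H-chromen-4-one (3-hydroxyl cis to the C2 methyl; key-step product) | COc1c(O)c2c(c(OC)c1OC)O[C@](C)(CC[C@]1(C)CCC=C(C)[C@H]1C)[C@@H](O)C2=O | intermediate
28 | (2R)-5-hydroxy-6,7,8-trimethoxy-2-methyl-2-{2-[(1S,2S)-1,2,3-trimethylcyclohex-3-en-1-yl]ethyl}-2,3-dihydro-4H-chromen-4-one | COc1c(O)c2c(c(OC)c1OC)O[C@](C)(CC[C@]1(C)CCC=C(C)[C@H]1C)CC2=O | intermediate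
29 | (2R)-6,7,8-trimethoxy-2-methyl-2-{2-[(1S,2S)-1,2,3-trimethylcyclohex-3-en-1-yl]ethyl}-3,4-dihydro-2H-chromene-4,5-diol, both C4 epimers | COc1c(O)c2c(c(OC)c1OC)O[C@](C)(CC[C@]1(C)CCC=C(C)[C@H]1C)CC2O | intermediate
30 | (2R)-6,7,8-trimethoxy-2-methyl-2-{2-[(1S,2S)-1,2,3-trimethylcyclohex-3-en-1-yl]ethyl}-2H-chromen-5-ol | COc1c(O)c2c(c(OC)c1OC)O[C@](C)(CC[C@]1(C)CCC=C(C)[C@H]1C)C=C2 | target

Total step count: 20.
Longest linear sequence: 15 steps (steps 1, 2, 3, 6, 7, 8, 9, 10, 11, 15, 16, 17, 18, 19, 20).

Steps most likely to fail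

Step 17 (key step). What may go wrong: an outside nucleophile, or an acid-induced acyl or hydride shift, may consume the activated epoxide before a phenol has been set free, or closure may take place at C3 in the 5-exo sense. The fallback separates phenol release from epoxide activation. Setting out from diol 21, ethyl vinyl ether and PPTS would give 1,5-bis(1-ethoxyethoxy)-2,3,4-trimethoxybenzene F1 (acetal centres as a mixture). Lithiation with n-BuLi would give [2,6-bis(1-ethoxyethoxy)-3,4,5-trimethoxyphenyl]lithium F2, which adds to aldehyde 17 to give the epoxy carbinol F3. Perruthenate-catalysed oxidation would give the bis(ethoxyethyl) epoxy ketone F4. PPTS in ethanol at rt should then remove the far more labile ethoxyethyl acetals without activating the epoxide, so that diphenol 26 can be isolated. A separate ring closure with catalytic camphorsulfonic acid in CH2Cl2 at 0 °C brings the route back at 27.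

Step 18. What may go wrong: the samarium enolate may expel the aryloxide (retro-oxa-Michael ring opening and re-closure), which would erode the configuration at C2, or the aryl ketone may be reduced further. The fallback never forms an enolate at C3. Setting out from 27, reduction with LiBH(s-Bu)3 in THF at −78 °C should deliver hydride anti to the axial C2 methyl and give the cis-3,4-diol (2R,3S,4S)-6,7,8-trimethoxy-2-methyl-2-{2-[(1S,2S)-1,2,3-trimethylcyclohex-3-en-1-yl]ethyl}-3,4-dihydro-2H-chromene-3,4,5-triol F5. 1,1'-Thiocarbonyldiimidazole would convert it into the 3,4-cyclic thionocarbonate F6 (any thiocarbonyl imidazolide on the phenol being cleaved by methanol on work-up). Corey–Winter olefination with 1,3-dimethyl-2-phenyl-1,3,2-diazaphospholidine in THF at 40 °C would then give the target 30 directly.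

Step 2. What may go wrong: enolisation and rearrangement with the bulky boron controller may be slow or incomplete, or the enolate geometry or facial selectivity may be insufficient, so that the acid is formed with low conversion or low enantiomeric purity. The fallback is a racemic rearrangement followed by classical resolution. Setting out from 3, an ordinary Ireland–Claisen rearrangement (LDA, THF, −78 °C; Me3SiCl; warming to rt) would pass through the O-trimethylsilyl ketene acetal F7 (methyl cis to the geranyloxy oxygen) and the racemic trimethylsilyl ester F8 and give, after hydrolysis, the racemic like acid F9 with the same relative configuration through the same chair. Crystallisation of the 1-phenylethylammonium salt F10 of the (2S,3S) acid (using the amine enantiomer that makes this salt the less soluble one) and acidification would return the route at 5.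

Further compounds
F1 | step 17 | 1,5-bis(1-ethoxyethoxy)-2,3,4-trimethoxybenzene (acetal centres as a mixture) | CCOC(C)Oc1cc(OC(C)OCC)c(OC)c(OC)c1OC
F2 | step 17 | [2,6-bis(1-ethoxyethoxy)-3,4,5-trimethoxyphenyl]lithium | [Li]c1c(OC(C)OCC)c(OC)c(OC)c(OC)c1OC(C)OCC
F3 | step 17 | [2,6-bis(1-ethoxyethoxy)-3,4,5-trimethoxyphenyl][(2S,3S)-3-methyl-3-{2-[(1S,2S)-1,2,3-trimethylcyclohex-3-en-1-yl]ethyl}oxiran-2-yl]methanol (carbinol and acetal centres as mixtures) | CCOC(C)Oc1c(OC)c(OC)c(OC)c(OC(C)OCC)c1C(O)[C@@H]1O[C@@]1(C)CC[C@]1(C)CCC=C(C)[C@H]1C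
F4 | step 17 | [2,6-bis(1-ethoxyethoxy)-3,4,5-trimethoxyphenyl][(2R,3S)-3-methyl-3-{2-[(1S,2S)-1,2,3-trimethylcyclohex-3-en-1-yl]ethyl}oxiran-2-yl]methanone | CCOC(C)Oc1c(OC)c(OC)c(OC)c(OC(C)OCC)c1C(=O)[C@@H]1O[C@@]1(C)CC[C@]1(C)CCC=C(C)[C@H]1C
F5 | step 18 | (2R,3S,4S)-6,7,8-trimethoxy-2-methyl-2-{2-[(1S,2S)-1,2,3-trimethylcyclohex-3-en-1-yl]ethyl}-3,4-dihydro-2H-chromene-3,4,5-triol (3,4-cis) | COc1c(O)c2c(c(OC)c1OC)O[C@](C)(CC[C@]1(C)CCC=C(C)[C@H]1C)[C@@H](O)[C@H]2O
F6 | step 18 | 3,4-cyclic thionocarbonate of F5 | COc1c(O)c2c(c(OC)c1OC)O[C@](C)(CC[C@]1(C)CCC=C(C)[C@H]1C)[C@H]1OC(=S)O[C@@H]21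
F7 | step 2 | O-trimethylsilyl ketene acetal of 3 (methyl cis to the geranyloxy oxygen) | C/C=C(\OC/C=C(\C)CCC=C(C)C)O[Si](C)(C)C
F8 | step 2 | racemic trimethylsilyl (2S*,3S*)-3-ethenyl-2,3,7-trimethyloct-6-enoate | C=C[C@](C)(CCC=C(C)C)[C@H](C)C(=O)O[Si](C)(C)C.C=C[C@@](C)(CCC=C(C)C)[C@@H](C)C(=O)O[Si](C)(C)C
F9 | step 2 | racemic (2S*,3S*)-3-ethenyl-2,3,7-trimethyloct-6-enoic acid | C=C[C@](C)(CCC=C(C)C)[C@H](C)C(=O)O.C=C[C@@](C)(CCC=C(C)C)[C@@H](C)C(=O)O
F10 | step 2 | 1-phenylethylammonium (2S,3S)-3-ethenyl-2,3,7-trimethyloct-6-enoate (the amine, a single enantiomer, is drawn without its configuration) | C=C[C@](C)(CCC=C(C)C)[C@H](C)C(=O)[O-].CC([NH3+])c1ccccc1
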